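**Retrosynthetic overview**

- The strategy rests on the oxane ring O1–C2–C3–C4–C5–C6: C2 carries the CH2CH2–ring A chain, C4 the hydroxyl, C6 ring B, and O1–C2 and C5–C6 lie on opposite sides of the ring.
- The C4 alcohol is traced back to a ketone and then to a C3=C4 silyl enol ether; cutting O1–C2 and C5–C6 then gives a ring B aldehyde and an E-4-substituted 2-silyloxydiene, joined by a catalytic asymmetric hetero-Diels–Alder reaction that sets C2 and C6 cis.
- The diene comes from the ring A propanoic acid by benzylation, reduction, oxidation, Wittig olefination to the E-enone and silylation; the aldehyde is 5-hydroxyvanillin diacetate.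
- Both arenes are bought; the oxane is the only ring made, in the cycloaddition. C4 is set afterwards by hydride reduction, and the acetates and the benzyl ether are removed last.

Key step: step 7

Assumption: Rh2(S-BPTPI)4 (BPTPI = (S)-3-(benzo-fused phthalimido)piperidin-2-onate) is taken to open the Si face of the bound ring B aldehyde, as (6S) requires; if a first run shows the opposite sense, the mirror-image Rh2(R-BPTPI)4 is used and nothing else changes.

**Route**

Step 1
Reactants: 1 3-(4-hydroxy-3-methoxyphenyl)propanoic acid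
Product: 2 benzyl 3-[4-(benzyloxy)-3-methoxyphenyl]propanoate
Conditions: BnBr (2.3 equiv), K2CO3, DMF, rt to 60 °C
Reagents that add atoms: benzyl bromide, BrCc1ccccc1
Why: Williamson O-alkylation of the phenoxide and SN2 alkylation of the carboxylate by benzyl bromide protect the phenol and give an ester ready for reduction in one operation.

Step 2
Reactants: 2 benzyl 3-[4-(benzyloxy)-3-methoxyphenyl]propanoate
Product: 3 3-[4-(benzyloxy)-3-methoxyphenyl]propan-1-ol
Conditions: LiAlH4, THF, 0 °C; aqueous work-up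
Reagents that add atoms: none
Why: Hydride reduction of the ester gives the primary alcohol, and the aryl benzyl ether and aryl methyl ether are inert to LiAlH4.

Step 3
Reactants: 3 3-[4-(benzyloxy)-3-methoxyphenyl]propan-1-ol
Product: 4 3-[4-(benzyloxy)-3-methoxyphenyl]propanal
Conditions: Dess–Martin periodinane, CH2Cl2, 0 °C to rt
Reagents that add atoms: none
Why: Dess–Martin oxidation stops cleanly at the aldehyde and does not touch the electron-rich arene or the benzyl ether.

Step 4
Reactants: 4 3-[4-(benzyloxy)-3-methoxyphenyl]propanal; 5 1-(triphenylphosphoranylidene)propan-2-one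
Product: 6 (E)-6-[4-(benzyloxy)-3-methoxyphenyl]hex-3-en-2-one
Conditions: toluene, 80 °C
Reagents that add atoms: none
Why: Wittig olefination with a keto-stabilised ylide is reversible up to the oxaphosphetane and therefore delivers the E-enone.

Step 5
Reactants: 6 (E)-6-[4-(benzyloxy)-3-methoxyphenyl]hex-3-en-2-one
Product: 7 (E)-6-[4-(benzyloxy)-3-methoxyphenyl]-2-(triethylsilyloxy)hexa-1,3-diene
Conditions: Et3SiOTf, Et3N, Et2O, 0 °C; cold NaHCO3 wash, pentane extraction, used without chromatography on acidic silica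
Reagents that add atoms: triethylsilyl trifluoromethanesulfonate, CC[Si](CC)(CC)OS(=O)(=O)C(F)(F)F
Why: Soft enolisation (O-silylation of the enone, then amine deprotonation of the methyl group) gives the cross-conjugated 2-silyloxydiene and leaves the E C3=C4 bond untouched.

Step 6
Reactants: 8 3,4-dihydroxy-5-methoxybenzaldehyde
Product: 9 3,4-diacetoxy-5-methoxybenzaldehyde
Conditions: Ac2O, pyridine, 4-(dimethylamino)pyridine (cat.), CH2Cl2, 0 °C to rt
Reagents that add atoms: acetic anhydride, CC(=O)OC(C)=O
Why: Nucleophile-catalysed O-acetylation of both phenols proceeds under basic conditions that leave the aldehyde alone.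

Step 7
Reactants: 7 (E)-6-[4-(benzyloxy)-3-methoxyphenyl]-2-(triethylsilyloxy)hexa-1,3-diene; 9 3,4-diacetoxy-5-methoxybenzaldehyde
Product: 10 (2S,6S)-2-{2-[4-(benzyloxy)-3-methoxyphenyl]ethyl}-6-(3,4-diacetoxy-5-methoxyphenyl)-4-(triethylsilyloxy)-5,6-dihydro-2H-pyran (2,6-cis)
Conditions: Rh2(S-BPTPI)4 (2 mol %), 4 Å molecular sieves, CH2Cl2, 0 °C to rt; filtration through Et3N-deactivated silica
Reagents that add atoms: none
Why: Hetero-Diels–Alder reaction: the aldehyde oxygen of 9 binds an axial site of the chiral dirhodium carboxamidate (each rhodium divalent), which lowers the C=O acceptor orbital, and diene 7 adds in a concerted, asynchronous [4+2] mode in which the C5–C6 bond (diene CH2 terminus to carbonyl carbon) runs ahead of O1–C2. The closest known reaction type is the enantioselective hetero-Diels–Alder addition of aldehydes to 4-substituted 2-silyloxy-1,3-dienes under chiral Lewis acids of this dirhodium class, here applied to a new aldehyde and diene pair. The oxane ring is closed by intermolecular [4+2] cycloaddition, four diene carbons plus the C=O unit, with both ring bonds made in the one step. C6 is set by the catalyst, whose ligand wall leaves the Si face of the bound aldehyde open, and C2 is set relative to C6 by the endo transition state (ring B under the diene, catalyst anti to ring B on oxygen) together with the E geometry of the diene, which places the chain and ring B cis. The step needs regio-, endo- and enantioface selectivity and must outrun an open-chain Mukaiyama aldol path: the 2-silyloxy group makes C1 of the diene the nucleophilic terminus, and the two acetates cancel most of the donor power of the ring B oxygens so that the aldehyde stays electrophilic enough for a diene that lacks a 1-alkoxy group.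

Step 8
Reactants: 10 (2S,6S)-4-silyloxy-5,6-dihydro-2H-pyran cycloadduct
Product: 11 (2S,6S)-2-{2-[4-(benzyloxy)-3-methoxyphenyl]ethyl}-6-(3,4-diacetoxy-5-methoxyphenyl)oxan-4-one (2,6-cis)
Conditions: 1 M aq. HCl, THF, 0 °C, short reaction time
Reagents that add atoms: none
Why: Acid hydrolysis of the silyl enol ether (protonation at C3, loss of silicon from oxygen) frees the ketone without touching C2 or C6, and brief cold dilute acid spares the aryl acetates.

Step 9
Reactants: 11 (2S,6S)-2,6-cis-oxan-4-one
Product: 12 (2S,4R,6S)-2-{2-[4-(benzyloxy)-3-methoxyphenyl]ethyl}-6-(3,4-diacetoxy-5-methoxyphenyl)oxan-4-ol (all-cis)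
Conditions: NaBH4, MeOH/THF (1:1), −40 °C
Reagents that add atoms: none
Why: Ketone reduction by a small hydride: axial attack on the chair with the C2 and C6 substituents equatorial should give the equatorial (4R) alcohol, all-cis, and the low temperature keeps the aryl acetates in place.

Step 10
Reactants: 12 (2S,4R,6S)-oxan-4-ol with ring B diacetate
Product: 13 (2S,4R,6S)-2-{2-[4-(benzyloxy)-3-methoxyphenyl]ethyl}-6-(3,4-dihydroxy-5-methoxyphenyl)oxan-4-ol
Conditions: K2CO3, degassed MeOH, 0 °C, Ar; then aq. NH4Cl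
Reagents that add atoms: none
Why: Base-promoted transesterification (methanolysis) removes both aryl acetates rapidly, cannot affect the secondary alcohol or the ring stereocentres, and is run without oxygen to protect the catechol.

Step 11
Reactants: 13 (2S,4R,6S)-benzyl ether triol
Product: 14 (2S,4R,6S)-6-(3,4-dihydroxy-5-methoxyphenyl)-2-[2-(4-hydroxy-3-methoxyphenyl)ethyl]oxan-4-ol (CNP0399218.1)
Conditions: H2 (1 atm), 10% Pd/C, EtOAc, rt, stopped at full conversion
Reagents that add atoms: none
Why: Catalytic hydrogenolysis cleaves the aryl benzyl ether under neutral conditions in which the three stereocentres and the secondary alcohol are not at risk.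

**Compound list**

1 | 3-(4-hydroxy-3-methoxyphenyl)propanoic acid | COc1cc(CCC(=O)O)ccc1O | starting material
2 | benzyl 3-[4-(benzyloxy)-3-methoxyphenyl]propanoate | COc1cc(CCC(=O)OCc2ccccc2)ccc1OCc1ccccc1 | intermediate
3 | 3-[4-(benzyloxy)-3-methoxyphenyl]propan-1-ol | COc1cc(CCCO)ccc1OCc1ccccc1 | intermediate
4 | 3-[4-(benzyloxy)-3-methoxyphenyl]propanal | COc1cc(CCC=O)ccc1OCc1ccccc1 | intermediate
5 | 1-(triphenylphosphoranylidene)propan-2-one | CC(=O)C=P(c1ccccc1)(c1ccccc1)c1ccccc1 | starting material
6 | (E)-6-[4-(benzyloxy)-3-methoxyphenyl]hex-3-en-2-one | COc1cc(CC/C=C/C(C)=O)ccc1OCc1ccccc1 | intermediate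
7 | (E)-6-[4-(benzyloxy)-3-methoxyphenyl]-2-(triethylsilyloxy)hexa-1,3-diene | COc1cc(CC/C=C/C(=C)O[Si](CC)(CC)CC)ccc1OCc1ccccc1 | intermediate
8 | 3,4-dihydroxy-5-methoxybenzaldehyde (5-hydroxyvanillin) | COc1cc(C=O)cc(O)c1O | starting material
9 | 3,4-diacetoxy-5-methoxybenzaldehyde | COc1cc(C=O)cc(OC(C)=O)c1OC(C)=O | intermediate
10 | (2S,6S)-2-{2-[4-(benzyloxy)-3-methoxyphenyl]ethyl}-6-(3,4-diacetoxy-5-methoxyphenyl)-4-(triethylsilyloxy)-5,6-dihydro-2H-pyran | COc1cc(CC[C@H]2C=C(O[Si](CC)(CC)CC)C[C@@H](c3cc(OC(C)=O)c(OC(C)=O)c(OC)c3)O2)ccc1OCc1ccccc1 | intermediate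
11 | (2S,6S)-2-{2-[4-(benzyloxy)-3-methoxyphenyl]ethyl}-6-(3,4-diacetoxy-5-methoxyphenyl)oxan-4-one | COc1cc(CC[C@H]2CC(=O)C[C@@H](c3cc(OC(C)=O)c(OC(C)=O)c(OC)c3)O2)ccc1OCc1ccccc1 | intermediate
12 | (2S,4R,6S)-2-{2-[4-(benzyloxy)-3-methoxyphenyl]ethyl}-6-(3,4-diacetoxy-5-methoxyphenyl)oxan-4-ol | COc1cc(CC[C@H]2C[C@@H](O)C[C@@H](c3cc(OC(C)=O)c(OC(C)=O)c(OC)c3)O2)ccc1OCc1ccccc1 | intermediate
13 | (2S,4R,6S)-2-{2-[4-(benzyloxy)-3-methoxyphenyl]ethyl}-6-(3,4-dihydroxy-5-methoxyphenyl)oxan-4-ol | COc1cc(CC[C@H]2C[C@@H](O)C[C@@H](c3cc(O)c(O)c(OC)c3)O2)ccc1OCc1ccccc1 | intermediate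
14 | (2S,4R,6S)-6-(3,4-dihydroxy-5-methoxyphenyl)-2-[2-(4-hydroxy-3-methoxyphenyl)ethyl]oxan-4-ol (CNP0399218.1) | COc1cc(CC[C@H]2C[C@@H](O)C[C@@H](c3cc(O)c(O)c(OC)c3)O2)ccc1O | target

**Step count**

Total: 11 steps. Longest linear sequence: 10 steps (steps 1, 2, 3, 4, 5, 7, 8, 9, 10, 11); step 6 is the one-step side branch.

**Steps most likely to fail**

1. Step 7. The cycloaddition may be sluggish because the diene has no 1-alkoxy group, enantioface control may erode, or the reaction may divert to an open-chain Mukaiyama aldol path. Fallback, setting out from 4 and 9: Brown allylation of 4 with B-allyldiisopinocampheylborane (the enantiomer that gives the S carbinol; Et2O, −78 °C, then NaOH/H2O2) gives (S)-1-[4-(benzyloxy)-3-methoxyphenyl]hex-5-en-3-ol F1. Prins cyclisation of F1 with 9 in CF3CO2H/CH2Cl2 at 0 °C proceeds through the chair oxocarbenium ion with both substituents equatorial and equatorial capture by trifluoroacetate, giving (2S,4R,6S)-2-{2-[4-(benzyloxy)-3-methoxyphenyl]ethyl}-6-(3,4-diacetoxy-5-methoxyphenyl)oxan-4-yl trifluoroacetate F2. The deactivated ring B should restrain oxonia-Cope scrambling. K2CO3 in degassed MeOH then cleaves the trifluoroacetate and both aryl acetates, and the route is rejoined at 13.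

2. Step 5. Enolisation may drift to the γ-position and give the linear dienol ether, and the triethylsilyl dienol ether may hydrolyse during isolation. Fallback, setting out from 6: kinetic deprotonation of the methyl group with LDA in THF at −78 °C and trapping with t-BuMe2SiOTf gives the chromatography-stable (E)-6-[4-(benzyloxy)-3-methoxyphenyl]-2-(tert-butyldimethylsilyloxy)hexa-1,3-diene F3. Cycloaddition of F3 with 9 under the catalyst of step 7 gives (2S,6S)-2-{2-[4-(benzyloxy)-3-methoxyphenyl]ethyl}-6-(3,4-diacetoxy-5-methoxyphenyl)-4-(tert-butyldimethylsilyloxy)-5,6-dihydro-2H-pyran F4. Hydrolysis of F4 with CF3CO2H in wet CH2Cl2 at 0 °C rejoins the route at 11.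

3. Step 11. The benzylic C6–O1 bond of the oxane may be hydrogenolysed alongside the benzyl ether, because ring B as a free catechol is electron-rich. Fallback, setting out from 12: hydrogenolysis (H2, 10% Pd/C, EtOAc) while ring B is still deactivated as its diacetate gives (2S,4R,6S)-6-(3,4-diacetoxy-5-methoxyphenyl)-2-[2-(4-hydroxy-3-methoxyphenyl)ethyl]oxan-4-ol F5. Methanolysis of F5 (K2CO3, degassed MeOH, 0 °C, Ar) then gives 14 directly.

**Further compounds**

F1 | step 7 | (S)-1-[4-(benzyloxy)-3-methoxyphenyl]hex-5-en-3-ol | COc1cc(CC[C@H](O)CC=C)ccc1OCc1ccccc1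
F2 | step 7 | (2S,4R,6S)-2-{2-[4-(benzyloxy)-3-methoxyphenyl]ethyl}-6-(3,4-diacetoxy-5-methoxyphenyl)oxan-4-yl trifluoroacetate | COc1cc(CC[C@H]2C[C@@H](OC(=O)C(F)(F)F)C[C@@H](c3cc(OC(C)=O)c(OC(C)=O)c(OC)c3)O2)ccc1OCc1ccccc1
F3 | step 5 | (E)-6-[4-(benzyloxy)-3-methoxyphenyl]-2-(tert-butyldimethylsilyloxy)hexa-1,3-diene | COc1cc(CC/C=C/C(=C)O[Si](C)(C)C(C)(C)C)ccc1OCc1ccccc1
F4 | step 5 | (2S,6S)-2-{2-[4-(benzyloxy)-3-methoxyphenyl]ethyl}-6-(3,4-diacetoxy-5-methoxyphenyl)-4-(tert-butyldimethylsilyloxy)-5,6-dihydro-2H-pyran | COc1cc(CC[C@H]2C=C(O[Si](C)(C)C(C)(C)C)C[C@@H](c3cc(OC(C)=O)c(OC(C)=O)c(OC)c3)O2)ccc1OCc1ccccc1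
F5 | step 11 | (2S,4R,6S)-6-(3,4-diacetoxy-5-methoxyphenyl)-2-[2-(4-hydroxy-3-methoxyphenyl)ethyl]oxan-4-ol | COc1cc(CC[C@H]2C[C@@H](O)C[C@@H](c3cc(OC(C)=O)c(OC(C)=O)c(OC)c3)O2)ccc1O
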